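(The constants used here were drawn at random within sensible limits; no experiment stands behind them.)

Start from the moment of reading: the instant at which 5.0 % of the starting material counts as converted, catalyst-bound material included.

    starting material + protic impurity → quenched substrate (k1 = 1.8 × 10⁻⁴ L mol⁻¹ s⁻¹)
    catalyst intermediate C → by-product + catalyst intermediate D (k2 = 0.12 s⁻¹)
    starting material + free catalyst ⇌ catalyst intermediate A (K3 = 4.6 L mol⁻¹, k3 = 0.010 L mol⁻¹ s⁻¹)
    catalyst intermediate E → free catalyst + product (k4 = 0.47 s⁻¹)
    catalyst intermediate D → catalyst intermediate E (k5 = 0.022 s⁻¹)
    reagent + catalyst intermediate B → catalyst intermediate C (k6 = 0.084 L mol⁻¹ s⁻¹)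
    catalyst intermediate A ⇌ catalyst intermediate B (K7 = 33, k7 = 0.0024 s⁻¹)

starting material 1.0 M; reagent 2.00 M; protic impurity 1.00 M; free catalyst 25 mM

- what is bound to the catalyst counts as converted
- charge of starting material (flask): 1.0 M

- the form that holds most of the catalyst when 5.0 % of the starting material are converted (catalyst intermediate C / catalyst intermediate E / catalyst intermediate B / catalyst intermediate D / catalyst intermediate A / free catalyst)
- its share of the catalyst then
- factor on the rate of making product when 5.0 % of the starting material are converted if reagent is charged twice over
- factor on the rate when 5.0 % of the starting material are converted if free catalyst is charged at 250 mM instead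

Two steps use starting material at the outset, the quench and the binding to free catalyst. If both kept their first rates, the mark would arrive at

t′ = mark ÷ (quench rate + binding rate) = 116 s.

But binding relaxes, with time constant τ = 82.1 s, toward a bound level of 20.5 mM. So I put the bound amount at t′ at x′ = 15.5 mM. Put that back in and let the quench supply the remainder:

t″ = (mark − x′) ÷ quench rate = 191 s.

Now fold this into one number, θ, the reading time multiplied by the forward rate constant of catalyst intermediate A going to catalyst intermediate B, which counts the lifetimes of catalyst intermediate A that fit before you look:

θ = 0.459.

θ is below one, while τ is shorter than t″. By this reckoning catalyst has had time to bind, and less than one lifetime of catalyst intermediate A has passed, so I name catalyst intermediate A the resting state at this reading.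

Is one number enough? θ points to the form but does not give its share, which also needs the bound amount at t″, x″ = 18.5 mM. Catalyst intermediate A started from zero, so as a rough allowance I charge half of θ as passed onward, and I get

share = (x″ ÷ catalyst charged)(1 − θ/2) = 57.1 %.

Catalyst intermediate B waits w = 5.95 s for reagent, far less than t″. Doubling the reagent removes half of that wait, so I expect a factor of about 1.02.

The forecast gives catalyst intermediate A at 57 % (range 48 % to 65 %), a reagent factor of 1.01 and a catalyst factor of 0.17, with “reagent capture far too fast to matter when doubled”.

The flask reaches the mark at 2.97 min, with catalyst intermediate A holding 58.9 % of the catalyst, and doubling the reagent gives a factor of 1.01. With that time, θ is 0.428, still below one. Now take the flask charged with free catalyst at 250 mM: the first round of the reckoning gives 18.7 s, so θ is about 0.0448 there, and the θ of the first flask, taken at the time it reached the mark, is ten times that. In the 250 mM flask, the rate of making product at the mark is 0.171 times the 0.109 M h⁻¹ of the first flask, or 0.0186 M h⁻¹.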